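Numbering: lactone O1, C2 (C=O), C3 (=CH2), C4H2, C5H; side chain C1'H2, C2'(CH3)(OH), C3'H(OH), C4'H2–O–coumarin. Everything rests on C5 of the butyrolactone ring: it is a carbinol carbon flanked by two methylenes (C4 and C1'), so it is treated as a 1,3-dithiane carbon alkylated on both sides. In one flask a silyl dithiane anion opens a C1'/C2' epoxide at C1', the silyl group shifts from carbon to the tertiary O2', and the relayed anion is allylated by 2,3-dibromopropene (C5–C4). The precursor is the erythro 2-methyl-2-substituted oxirane whose O3' and O4' are tied into one p-methoxybenzylidene acetal.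

Key step: step 4

Remarks on the chemistry
- Configuration: the target is (5S,2'S,3'R). O2'/O3' are erythro (set by the epoxy alcohol) and O5/O2' are 1,3-syn (set by the directed ketone reduction). No structure needed correcting.
- Protecting groups of the epoxide: O3' is not carried as a trialkylsilyl ether. Such a group would sit next to the tertiary alkoxide of the key step, where O→O silyl transfer could compete with the C→O shift, and it would add bulk at the site of the hindered silyl transfer. It would also be lost together with the O2' silyl group, and the resulting γ-hydroxy ketone would close to a lactol before C5 is reduced. A p-methoxybenzylidene acetal over O3'/O4', made from the PMB ether already present, avoids this. DIBAL later frees only O4', so the aryl ether is made while O4'–H is the only free hydroxyl and before any ketone or exo-methylene lactone exists.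
- Assumption: 1, 2 (0.5 M in THF), 6, 7 and 13 are purchased.

Step 1
Reactants: 1 (4-methoxybenzyloxy)acetaldehyde; 2 isopropenylmagnesium bromide
Product: 3 rac-1-[(4-methoxybenzyl)oxy]-3-methylbut-3-en-2-ol
Conditions: THF, −78 → 0 °C; aq NH4Cl
Reagents that add atoms: none
Why: Grignard 1,2-addition of an alkenylmagnesium halide to an aldehyde at low temperature; the carbinol centre is formed racemic on purpose and is resolved in step 2.

Step 2
Reactants: 3 rac-1-[(4-methoxybenzyl)oxy]-3-methylbut-3-en-2-ol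
Product: 4 (1R)-2-[(4-methoxybenzyl)oxy]-1-[(2S)-2-methyloxiran-2-yl]ethan-1-ol (erythro epoxy alcohol)
Conditions: Ti(OiPr)4 (10 mol%), D-(−)-DIPT (15 mol%), t-BuOOH (0.5 equiv), 4 Å MS, CH2Cl2, −20 °C
Reagents that add atoms: tert-butyl hydroperoxide, CC(C)(C)OO
Why: Sharpless kinetic resolution, in which the (S)-alcohol is the fast-reacting enantiomer with D-(−)-tartrate and takes oxygen on the alkene face anti to its CH2OPMB group, setting the (S)-oxirane carbon erythro to the carbinol (labelled R in 4) and leaving the (R)-alcohol behind; catalytic titanium, sieves and sub-stoichiometric oxidant protect the 2,2-disubstituted epoxide.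

Step 3
Reactants: 4 (1R)-2-[(4-methoxybenzyl)oxy]-1-[(2S)-2-methyloxiran-2-yl]ethan-1-ol
Product: 5 (4R)-2-(4-methoxyphenyl)-4-[(2S)-2-methyloxiran-2-yl]-1,3-dioxolane (either epimer at the acetal carbon)
Conditions: DDQ (1.2 equiv), 4 Å MS, CH2Cl2, 0 °C → rt
Reagents that add atoms: none
Why: Anhydrous DDQ oxidative acetalisation of a hydroxy PMB ether, in which benzylic hydride abstraction gives an oxocarbenium ion that the vicinal hydroxyl captures in a 5-exo closure; the neutral medium spares the epoxide, no existing stereocentre is involved, and the acetal centre is removed in step 5.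

Step 4
Reactants: 5 (4R)-2-(4-methoxyphenyl)-4-[(2S)-2-methyloxiran-2-yl]-1,3-dioxolane; 6 2-(tert-butyldimethylsilyl)-1,3-dithiane; 7 2,3-dibromopropene
Product: 11 2-(2-bromoprop-2-en-1-yl)-2-{(2S)-2-[(tert-butyldimethylsilyl)oxy]-2-[(4R)-2-(4-methoxyphenyl)-1,3-dioxolan-4-yl]propyl}-1,3-dithiane, via lithiated silyl dithiane 8 (not isolated), via tertiary lithium alkoxide 9 (not isolated), via O-silylated lithio dithiane 10 (not isolated)
Conditions: 6, t-BuLi, Et2O, −78 → −45 °C; 5, −78 → 0 °C; then 7, HMPA/Et2O, −78 °C → rt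
Reagents that add atoms: none
Why: Lithiation of 6 gives anion 8, which attacks epoxide 5 by SN2 at its only accessible carbon, the unsubstituted CH2 (C1'), forming C1'–C5 and the tertiary lithium alkoxide 9, which should persist in ether. Adding HMPA together with 7 loosens the O–Li pair, so silicon migrates from carbon to O2' through a five-membered pentacoordinate silicate (1,4-Brook rearrangement), and the sulfur-stabilised carbanion 10 is trapped by the allylic C–Br of 7 to form C5–C4. The closest known reaction type is the solvent-gated three-component anion relay coupling of a 2-silyl-1,3-dithiane with an epoxide and then an alkyl halide. No ring is closed and no stereocentre is created; C2' and C3' pass from 5 unchanged because no bond to either is broken. The step needs site selectivity (CH2 versus the fully substituted epoxide carbon, allylic versus vinylic bromide), which the substitution patterns of 5 and 7 secure, and order selectivity (no silyl shift before the second electrophile is present), which withholding HMPA secures. The compact cyclic acetal offers no second silyl group and little bulk beside the tertiary alkoxide, which should help the hindered silyl transfer.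

Step 5
Reactants: 11 2-(2-bromoprop-2-en-1-yl)-2-{(2S)-2-[(tert-butyldimethylsilyl)oxy]-2-[(4R)-2-(4-methoxyphenyl)-1,3-dioxolan-4-yl]propyl}-1,3-dithiane
Product: 12 (2R,3S)-4-[2-(2-bromoprop-2-en-1-yl)-1,3-dithian-2-yl]-3-[(tert-butyldimethylsilyl)oxy]-2-[(4-methoxybenzyl)oxy]-3-methylbutan-1-ol
Conditions: DIBAL-H (3 equiv), CH2Cl2, −78 → 0 °C; Rochelle salt
Reagents that add atoms: none
Why: Reductive opening of a p-methoxybenzylidene acetal with DIBAL-H, in which aluminium binds the less hindered primary O4', the C–O4' bond ionises and hydride quenches the oxocarbenium ion, leaving PMB on the hindered O3' and a free primary alcohol; both acetal epimers converge, and thioketal, vinyl bromide and silyl ether are inert at or below 0 °C.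

Step 6
Reactants: 12 (2R,3S)-4-[2-(2-bromoprop-2-en-1-yl)-1,3-dithian-2-yl]-3-[(tert-butyldimethylsilyl)oxy]-2-[(4-methoxybenzyl)oxy]-3-methylbutan-1-ol; 13 umbelliferone (7-hydroxy-2H-chromen-2-one)
Product: 14 7-{[(2R,3S)-4-[2-(2-bromoprop-2-en-1-yl)-1,3-dithian-2-yl]-3-[(tert-butyldimethylsilyl)oxy]-2-[(4-methoxybenzyl)oxy]-3-methylbutyl]oxy}-2H-chromen-2-one
Conditions: PPh3, DIAD, THF, 0 °C → rt
Reagents that add atoms: none
Why: Mitsunobu etherification, in which the acidic phenol displaces the activated primary alkoxyphosphonium by SN2 at C4', the only free hydroxyl in 12, so no stereocentre is touched and the coumarin is attached before any ketone or enoate is present.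

Step 7
Reactants: 14 7-{[(2R,3S)-4-[2-(2-bromoprop-2-en-1-yl)-1,3-dithian-2-yl]-3-[(tert-butyldimethylsilyl)oxy]-2-[(4-methoxybenzyl)oxy]-3-methylbutyl]oxy}-2H-chromen-2-one
Product: 15 7-{[(2R,3S)-4-[2-(2-bromoprop-2-en-1-yl)-1,3-dithian-2-yl]-3-hydroxy-2-[(4-methoxybenzyl)oxy]-3-methylbutyl]oxy}-2H-chromen-2-one
Conditions: 48% aq HF, MeCN, 0 °C → rt
Reagents that add atoms: none
Why: Desilylation with aqueous HF, which should cleave the hindered tertiary TBS ether while PMB ether, thioketal, vinyl bromide and coumarin are stable; freeing O2'–H before the ketone is unmasked keeps fluoride and acid away from a tertiary aldol.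

Step 8
Reactants: 15 7-{[(2R,3S)-4-[2-(2-bromoprop-2-en-1-yl)-1,3-dithian-2-yl]-3-hydroxy-2-[(4-methoxybenzyl)oxy]-3-methylbutyl]oxy}-2H-chromen-2-one
Product: 16 7-{[(2R,3S)-7-bromo-3-hydroxy-2-[(4-methoxybenzyl)oxy]-3-methyl-5-oxooct-7-en-1-yl]oxy}-2H-chromen-2-one
Conditions: MeI, CaCO3, MeCN/H2O (9:1), 45 °C
Reagents that add atoms: water, O
Why: Alkylative thioketal hydrolysis, in which S-methylation makes sulfur a leaving group and water adds to the thionium ion; the carbonate-buffered, near-neutral medium should spare the tertiary aldol (no retro-aldol or dehydration), the 2-bromoallyl ketone (no shift into conjugation) and the PMB ether.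

Step 9
Reactants: 16 7-{[(2R,3S)-7-bromo-3-hydroxy-2-[(4-methoxybenzyl)oxy]-3-methyl-5-oxooct-7-en-1-yl]oxy}-2H-chromen-2-one
Product: 18 7-{[(2R,3S,5R)-7-bromo-3,5-dihydroxy-2-[(4-methoxybenzyl)oxy]-3-methyloct-7-en-1-yl]oxy}-2H-chromen-2-one, via diethylborinate chelate 17 (not isolated)
Conditions: Et2BOMe, THF/MeOH (4:1), rt → −78 °C; NaBH4, −78 °C; AcOH, then MeOH co-evaporation
Reagents that add atoms: none
Why: Narasaka–Prasad reduction, in which O2'–H is exchanged to the borinate 17, boron chelates the ketone in a six-membered half-chair with the large C3' chain equatorial, and external borohydride adds axially so that C4 also ends equatorial, giving the 1,3-syn diol with the C5 geometry of the target (labelled R here only because the bromine-bearing branch outranks the C2' branch); the 7-alkoxycoumarin should not be reduced at −78 °C, and boron is stripped with MeOH/AcOH instead of alkaline peroxide.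

Step 10
Reactants: 18 7-{[(2R,3S,5R)-7-bromo-3,5-dihydroxy-2-[(4-methoxybenzyl)oxy]-3-methyloct-7-en-1-yl]oxy}-2H-chromen-2-one
Product: 19 7-{[(2R,3S)-3-hydroxy-2-[(4-methoxybenzyl)oxy]-3-methyl-4-[(2S)-4-methylidene-5-oxooxolan-2-yl]butyl]oxy}-2H-chromen-2-one
Conditions: Pd(PPh3)4 (5 mol%), CO (1 atm), Et3N, MeCN, 60 °C
Reagents that add atoms: carbon monoxide, [C-]#[O+]
Why: Palladium-catalysed cyclocarbonylation of a 2-bromo homoallylic alcohol, in which oxidative addition into the vinyl C–Br bond, CO insertion and capture of the acyl-palladium by O5–H close the five-membered lactone (favoured over the seven-membered ring through the tertiary O2'–H); the exocyclic methylene arises directly and C5 is retained because its C–O bond is not broken.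

Step 11
Reactants: 19 7-{[(2R,3S)-3-hydroxy-2-[(4-methoxybenzyl)oxy]-3-methyl-4-[(2S)-4-methylidene-5-oxooxolan-2-yl]butyl]oxy}-2H-chromen-2-one
Product: 20 7-{[(2R,3S)-2,3-dihydroxy-3-methyl-4-[(2S)-4-methylidene-5-oxooxolan-2-yl]butyl]oxy}-2H-chromen-2-one (CNP0216562.1)
Conditions: DDQ, CH2Cl2/pH 7 buffer (10:1), 0 °C → rt
Reagents that add atoms: none
Why: Oxidative PMB ether cleavage, in which DDQ forms the benzylic oxocarbenium ion and water in the biphasic medium hydrolyses it to 4-methoxybenzaldehyde and free O3'–H; the exo-methylene lactone, the coumarin and the tertiary alcohol are not oxidised and no stereocentre is involved.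

Compound list
1 | (4-methoxybenzyloxy)acetaldehyde | COc1ccc(COCC=O)cc1 | starting material
2 | isopropenylmagnesium bromide | CC(=C)[Mg]Br | starting material
3 | rac-1-[(4-methoxybenzyl)oxy]-3-methylbut-3-en-2-ol | C=C(C)C(O)COCc1ccc(OC)cc1 | intermediate
4 | (1R)-2-[(4-methoxybenzyl)oxy]-1-[(2S)-2-methyloxiran-2-yl]ethan-1-ol | C[C@]1(CO1)[C@H](O)COCc2ccc(OC)cc2 | intermediate
5 | (4R)-2-(4-methoxyphenyl)-4-[(2S)-2-methyloxiran-2-yl]-1,3-dioxolane, acetal carbon either epimer | C[C@]1(CO1)[C@H]2COC(O2)c3ccc(OC)cc3 | intermediate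
6 | 2-(tert-butyldimethylsilyl)-1,3-dithiane | CC(C)(C)[Si](C)(C)C1SCCCS1 | starting material
7 | 2,3-dibromopropene | C=C(Br)CBr | starting material
8 | 2-lithio-2-(tert-butyldimethylsilyl)-1,3-dithiane | [Li]C1(SCCCS1)[Si](C)(C)C(C)(C)C | intermediate (not isolated)
9 | lithium (2S)-1-[2-(tert-butyldimethylsilyl)-1,3-dithian-2-yl]-2-[(4R)-2-(4-methoxyphenyl)-1,3-dioxolan-4-yl]propan-2-olate | CC(C)(C)[Si](C)(C)C1(SCCCS1)C[C@](C)(O[Li])[C@H]2COC(O2)c3ccc(OC)cc3 | intermediate (not isolated)
10 | 2-lithio-2-{(2S)-2-[(tert-butyldimethylsilyl)oxy]-2-[(4R)-2-(4-methoxyphenyl)-1,3-dioxolan-4-yl]propyl}-1,3-dithiane | [Li]C1(SCCCS1)C[C@](C)(O[Si](C)(C)C(C)(C)C)[C@H]2COC(O2)c3ccc(OC)cc3 | intermediate (not isolated)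
11 | 2-(2-bromoprop-2-en-1-yl)-2-{(2S)-2-[(tert-butyldimethylsilyl)oxy]-2-[(4R)-2-(4-methoxyphenyl)-1,3-dioxolan-4-yl]propyl}-1,3-dithiane | C=C(Br)CC1(SCCCS1)C[C@](C)(O[Si](C)(C)C(C)(C)C)[C@H]2COC(O2)c3ccc(OC)cc3 | intermediate
12 | (2R,3S)-4-[2-(2-bromoprop-2-en-1-yl)-1,3-dithian-2-yl]-3-[(tert-butyldimethylsilyl)oxy]-2-[(4-methoxybenzyl)oxy]-3-methylbutan-1-ol | C=C(Br)CC1(SCCCS1)C[C@](C)(O[Si](C)(C)C(C)(C)C)[C@H](OCc2ccc(OC)cc2)CO | intermediate
13 | umbelliferone (7-hydroxy-2H-chromen-2-one) | Oc1ccc2ccc(=O)oc2c1 | starting material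
14 | 7-{[(2R,3S)-4-[2-(2-bromoprop-2-en-1-yl)-1,3-dithian-2-yl]-3-[(tert-butyldimethylsilyl)oxy]-2-[(4-methoxybenzyl)oxy]-3-methylbutyl]oxy}-2H-chromen-2-one | C=C(Br)CC1(SCCCS1)C[C@](C)(O[Si](C)(C)C(C)(C)C)[C@H](OCc2ccc(OC)cc2)COc3ccc4ccc(=O)oc4c3 | intermediate
15 | 7-{[(2R,3S)-4-[2-(2-bromoprop-2-en-1-yl)-1,3-dithian-2-yl]-3-hydroxy-2-[(4-methoxybenzyl)oxy]-3-methylbutyl]oxy}-2H-chromen-2-one | C=C(Br)CC1(SCCCS1)C[C@](C)(O)[C@H](OCc2ccc(OC)cc2)COc3ccc4ccc(=O)oc4c3 | intermediate
16 | 7-{[(2R,3S)-7-bromo-3-hydroxy-2-[(4-methoxybenzyl)oxy]-3-methyl-5-oxooct-7-en-1-yl]oxy}-2H-chromen-2-one | C=C(Br)CC(=O)C[C@](C)(O)[C@H](OCc2ccc(OC)cc2)COc3ccc4ccc(=O)oc4c3 | intermediate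
17 | O3-diethylboryl derivative (boron chelate) of 16 | C=C(Br)CC(=O)C[C@](C)(OB(CC)CC)[C@H](OCc2ccc(OC)cc2)COc3ccc4ccc(=O)oc4c3 | intermediate (not isolated)
18 | 7-{[(2R,3S,5R)-7-bromo-3,5-dihydroxy-2-[(4-methoxybenzyl)oxy]-3-methyloct-7-en-1-yl]oxy}-2H-chromen-2-one | C=C(Br)C[C@H](O)C[C@](C)(O)[C@H](OCc2ccc(OC)cc2)COc3ccc4ccc(=O)oc4c3 | intermediate
19 | 7-{[(2R,3S)-3-hydroxy-2-[(4-methoxybenzyl)oxy]-3-methyl-4-[(2S)-4-methylidene-5-oxooxolan-2-yl]butyl]oxy}-2H-chromen-2-one | C=C1C[C@@H](C[C@](C)(O)[C@H](OCc2ccc(OC)cc2)COc3ccc4ccc(=O)oc4c3)OC1=O | intermediate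
20 | 7-{[(2R,3S)-2,3-dihydroxy-3-methyl-4-[(2S)-4-methylidene-5-oxooxolan-2-yl]butyl]oxy}-2H-chromen-2-one | C=C1C[C@@H](C[C@](C)(O)[C@H](O)COc2ccc3ccc(=O)oc3c2)OC1=O | target

Total step count: 11. Longest linear sequence: 11 steps (1 → 20); 2, 6, 7 and 13 enter as purchased compounds.

Steps most likely to fail

Step 4. The silyl shift from carbon to the hindered tertiary alkoxide may be too slow for the second alkylation to occur, or the relayed anion may dehydrobrominate 7 instead of substituting it. The fallback is a stepwise double alkylation of the dithiane (Corey–Seebach) without a Brook shift, setting out from 5. Opening of 5 with 2-lithio-1,3-dithiane (1,3-dithiane, n-BuLi, THF, −30 → 0 °C) should give 2-{(2S)-2-hydroxy-2-[(4R)-2-(4-methoxyphenyl)-1,3-dioxolan-4-yl]propyl}-1,3-dithiane F1. Silylation (TBSOTf, 2,6-lutidine, CH2Cl2, 0 °C) should give 2-{(2S)-2-[(tert-butyldimethylsilyl)oxy]-2-[(4R)-2-(4-methoxyphenyl)-1,3-dioxolan-4-yl]propyl}-1,3-dithiane F2. Deprotonation of F2 (t-BuLi, THF/HMPA, −78 °C) and alkylation with 7 comes back to the route at 11.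

Step 9. Facial selectivity may be poor, because the C2' methyl group must sit axial in the boron chelate, on the face from which hydride has to arrive. The fallback sets out from 16 and uses internal hydride delivery followed by inversion. Evans–Saksena reduction (Me4NBH(OAc)3, MeCN/AcOH, −30 °C) should give the 1,3-anti diol 7-{[(2R,3S,5S)-7-bromo-3,5-dihydroxy-2-[(4-methoxybenzyl)oxy]-3-methyloct-7-en-1-yl]oxy}-2H-chromen-2-one F3, since in that chair the axial methyl reinforces the preferred arrangement. Mitsunobu inversion of the only secondary hydroxyl (ClCH2CO2H, PPh3, DIAD, THF) should give (4R,6S,7R)-2-bromo-6-hydroxy-7-[(4-methoxybenzyl)oxy]-6-methyl-8-[(2-oxo-2H-chromen-7-yl)oxy]oct-1-en-4-yl chloroacetate F4. Removal of the chloroacetyl group (thiourea, NaHCO3, EtOH) comes back to the route at 18.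

Step 11. The benzylic cation may be captured by the neighbouring tertiary O2'–H to give a cyclic acetal, or be over-oxidised to an anisoate ester, instead of being hydrolysed cleanly. The fallback sets out from 19 and makes the acetal on purpose. Anhydrous oxidation (DDQ, 4 Å MS, CH2Cl2) should give 7-{[(4R,5S)-2-(4-methoxyphenyl)-5-methyl-5-{[(2S)-4-methylidene-5-oxooxolan-2-yl]methyl}-1,3-dioxolan-4-yl]methoxy}-2H-chromen-2-one F5. Mild acid hydrolysis (80% aq AcOH, rt → 40 °C) comes back to the route at 20.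

Further compounds
F1 | step 4 | 2-{(2S)-2-hydroxy-2-[(4R)-2-(4-methoxyphenyl)-1,3-dioxolan-4-yl]propyl}-1,3-dithiane | C1(SCCCS1)C[C@](C)(O)[C@H]2COC(O2)c3ccc(OC)cc3
F2 | step 4 | 2-{(2S)-2-[(tert-butyldimethylsilyl)oxy]-2-[(4R)-2-(4-methoxyphenyl)-1,3-dioxolan-4-yl]propyl}-1,3-dithiane | C1(SCCCS1)C[C@](C)(O[Si](C)(C)C(C)(C)C)[C@H]2COC(O2)c3ccc(OC)cc3
F3 | step 9 | 7-{[(2R,3S,5S)-7-bromo-3,5-dihydroxy-2-[(4-methoxybenzyl)oxy]-3-methyloct-7-en-1-yl]oxy}-2H-chromen-2-one | C=C(Br)C[C@@H](O)C[C@](C)(O)[C@H](OCc2ccc(OC)cc2)COc3ccc4ccc(=O)oc4c3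
F4 | step 9 | (4R,6S,7R)-2-bromo-6-hydroxy-7-[(4-methoxybenzyl)oxy]-6-methyl-8-[(2-oxo-2H-chromen-7-yl)oxy]oct-1-en-4-yl chloroacetate | C=C(Br)C[C@H](OC(=O)CCl)C[C@](C)(O)[C@H](OCc2ccc(OC)cc2)COc3ccc4ccc(=O)oc4c3
F5 | step 11 | 7-{[(4R,5S)-2-(4-methoxyphenyl)-5-methyl-5-{[(2S)-4-methylidene-5-oxooxolan-2-yl]methyl}-1,3-dioxolan-4-yl]methoxy}-2H-chromen-2-one, acetal carbon either epimer | C=C1C[C@@H](C[C@]2(C)OC(c3ccc(OC)cc3)O[C@@H]2COc4ccc5ccc(=O)oc5c4)OC1=O
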